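(The readings were computed from invented constants; the scatter is artificial.)

1. No single percentage limit can hold for both earlier runs: alder reads 7.4% at 3.00 h, level with its reading at 2.00 h, yet cedar already reads more than that, 26.5%, at 8.00 min.

| flask | substrate | temperature | remark | time |
|---|---|---|---|---|
| alder | 0.083 M | 32 °C | run made earlier |  |
| cedar | 0.50 M | 49 °C | run made earlier |  |
| ochre | 0.60 M | 55 °C |  | 3.0 h |
| amber | 0.40 M | 25 °C |  | 3.0 h |
| teal | 0.25 M | 45 °C |  | 3.0 h |
| red | 0.10 M | 25 °C |  | 3.0 h |

- alder (time / h: ring / %): 0.250: 5.5; 0.333: 5.4; 0.500: 5.6; 0.833: 6.2; 1.33: 6.7; 2.00: 7.4; 3.00: 7.4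
- cedar (time / min: ring / %): 8.00: 26.5; 15.0: 35.9; 25.0: 42.0; 30.0: 44.7; 40.0: 48.8; 50.0: 51.0; 60.0: 54.9

(readings scatter by 0.5 percentage points)

- all flasks from highest to lowest amount of ring, in percent of the substrate charged, at 3.0 h (ochre / amber / teal / red)
- the amount of ring, in percent of the substrate charged of the flask you put first, at 3.0 h
- the amount of ring, in percent of the substrate charged of the flask you put last, at 3.0 h

- what was read earlier has a scatter of 0.5 percentage points, one standard deviation
- a reading or a percentage of ring counts all its forms, free or not

2. So try a limit in concentration. Take c* = 6.14 mM, the stall amount: the ring concentration of alder's plateau, its last percentage times its charge. It is a reading, with the scatter of one, and it belongs to alder's temperature.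

3. Divide c* by a flask's charge C and you have the stall share s = c*/C, the percentage a flask shows if its ring stops at c*. Cedar's first reading already holds 21.6 times c*, so c* stops nothing at cedar's charge and temperature.

4. Now decide the next run. Red's charge lies close to alder's, at 0.10 M against 0.083 M, and red is colder, at 25 °C against 32 °C, so I commit red to its share, 6.14%. Don't spend your run on that recipe if you want ring. Ochre's share is 1.02%, lower than red's, and ochre lies beyond cedar in charge and temperature, so run ochre and expect it to climb as cedar did. Between amber and teal, c* gives you nothing.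

5. The forecast says ochre > amber > teal > red, with top 70% (60% to 80%) and low 8.5% (5.5% to 12%). Of red it says: “Red should stay close to alder, about 8–9%.” My share for red stands lower than its figure.

6. The flasks give ochre > teal > amber > red: ochre 75.5%, red 4.65%, and teal 63.5% over amber 16.4%, the reverse of the forecast's pair. At 3.00 h, red holds crystals 0% and ochre 73.9%. In concentration, red's ring is 4.65 mM, under c*, so my share overshot red by 1.5 percentage points. Ochre's ring is 73.8 times c*.

    substrate → ring (k = 0.00620 /min, Ea = 86.0 kJ/mol)
    2 substrate → open dimer (k = 0.00850 /M/min, Ea = 71.0 kJ/mol)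
    ring ⇌ isomer of the product (K = 10.0, k = 0.110 /min, Ea = 80.0 kJ/mol, ΔH = −46.0 kJ/mol)
    crystals ⇌ ring, rate k4*(cs4 - [ring]) while solid is left; crystals form when [ring] > cs4 (solubility = 10.0 mM, k = 3.20 /min)
    substrate ⇌ dormant form (K = 4.60, k = 0.00600 /min, Ea = 84.0 kJ/mol, ΔH = −14.0 kJ/mol)
    (constants at 25 °C)

7. Second flask: ochre's charge kept at 80 °C. Its share stays 1.02%, the charge being unchanged, so expect ring far past it, as in ochre. It gives 83.0% at 3.00 h, with crystals 81.4%.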